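**Retrosynthetic overview**

- Kushenol V comes from its tetrakis(methoxymethyl) ether by acetal cleavage. The single stereocenter C2 arrives with the ring B fragment and is never formed on the heterocycle.
- Ring C is the only ring that is built. O1–C8a and C4–C4a are disconnected in one aryne annulation between an (S)-β-silyloxy ester (ring B, C2, C3, C4) and 3,5-bis(methoxymethoxy)-4-prenylbenzyne (ring A). The C4–C4a acylation is the ring-closing event.
- Enabling feature: ring A is a phloroglucinol whose C5 oxygen is ortho to C4a. The C4a≡C8a aryne is therefore polarised to take O1 at C8a and to carry the carbanion at C4a, beside C5–O and within a six-membered reach of the ester carbonyl C4. The C6 prenyl group between C5–O and C7–O makes the parent phenol of the aryne precursor symmetric.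
- Ring A fragment from resorcinol: MOM-directed lithiation/prenylation, para C–H borylation/oxidation, ortho-bromination, retro-Brook rearrangement/triflation. Ring B fragment from 2,4-dihydroxy-5-methoxybenzaldehyde: aldol, oxidation, asymmetric transfer hydrogenation (sets C2), silylation.
- Order of ring formation: rings A and B are taken as benzenoid starting materials; ring C is formed in step 11, followed only by deprotection.

Key step: step 11

Assumption: the ring B aldehyde 2,4-dihydroxy-5-methoxybenzaldehyde is taken as a catalogue compound, and the sense of induction of the TsDPEN catalyst in step 9 is taken from its usual aryl ketone model.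

**Route**

Step 1
Reactants: 1 resorcinol
Product: 2 1,3-bis(methoxymethoxy)benzene
Conditions: MOMCl, i-Pr2NEt, CH2Cl2, 0 °C → rt
Reagents that add atoms: chloromethyl methyl ether (MOMCl), COCCl
Why: Double O-alkylation of the phenols (Williamson-type acetal ether formation) should give the bis-MOM ether, whose acetal oxygens direct the later ortho-lithiation and survive organolithium, boron and fluoride chemistry.

Step 2
Reactants: 2 1,3-bis(methoxymethoxy)benzene; 3 prenyl bromide (1-bromo-3-methylbut-2-ene)
Product: 5 1,3-bis(methoxymethoxy)-2-(3-methylbut-2-en-1-yl)benzene, via aryllithium 4 (not isolated)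
Conditions: n-BuLi, THF, 0 °C → rt; then CuI (10 mol%), 3, −78 °C → rt
Reagents that add atoms: n-butyllithium, [Li]CCCC (lithium of 4 only)
Why: Directed ortho-metalation removes the proton flanked by both MOM ethers, and copper-catalysed SN2 allylation of 4 should place the prenyl group between the two oxygens, which fixes the later C6 (not C8) position.

Step 3
Reactants: 5 1,3-bis(methoxymethoxy)-2-(3-methylbut-2-en-1-yl)benzene
Product: 7 3,5-bis(methoxymethoxy)-4-(3-methylbut-2-en-1-yl)phenol, via aryl pinacol boronate 6 (not isolated)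
Conditions: [Ir(OMe)(cod)]2 (1.5 mol%), dtbpy (3 mol%), B2pin2 (0.55 equiv), hexane, 60 °C; then THF, NaOH (aq.), H2O2 (30% aq.), 0 °C
Reagents that add atoms: bis(pinacolato)diboron, CC1(C)OB(OC1(C)C)B1OC(C)(C)C(C)(C)O1 (boryl group of 6); hydrogen peroxide, OO (phenol oxygen of 7)
Why: Sterically governed iridium-catalysed arene C–H borylation should take the only ring C–H without an ortho substituent (para to the prenyl group), and oxidation of the C–B bond then gives the phenol, while the trisubstituted alkene is expected to stay out of the borylation.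

Step 4
Reactants: 7 3,5-bis(methoxymethoxy)-4-(3-methylbut-2-en-1-yl)phenol
Product: 8 2-bromo-3,5-bis(methoxymethoxy)-4-(3-methylbut-2-en-1-yl)phenol
Conditions: NBS (1.0 equiv), CH2Cl2, −78 °C
Reagents that add atoms: N-bromosuccinimide, O=C1CCC(=O)N1Br
Why: Electrophilic aromatic bromination of the highly activated phenol should occur ortho to the free hydroxyl, the two ortho positions being equivalent by symmetry, and at −78 °C it should be far faster than attack on the prenyl alkene.

Step 5
Reactants: 8 2-bromo-3,5-bis(methoxymethoxy)-4-(3-methylbut-2-en-1-yl)phenol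
Product: 12 3,5-bis(methoxymethoxy)-4-(3-methylbut-2-en-1-yl)-2-(trimethylsilyl)phenyl trifluoromethanesulfonate, via aryl silyl ether 9 (not isolated), via aryllithium 10 (not isolated), via lithium phenoxide 11 (not isolated)
Conditions: HMDS, THF, 65 °C, then evaporation; n-BuLi, THF, −78 °C; Tf2O, −78 → 0 °C
Reagents that add atoms: hexamethyldisilazane, C[Si](C)(C)N[Si](C)(C)C; n-butyllithium, [Li]CCCC (lithium of 10 and 11 only); trifluoromethanesulfonic anhydride, O=S(=O)(OS(=O)(=O)C(F)(F)F)C(F)(F)F
Why: O-Silylation, bromine–lithium exchange, retro-Brook 1,3-shift of silicon from oxygen to carbon and triflation of the phenoxide is the standard one-flask assembly of an ortho-silylaryl triflate, and it should place SiMe3 between the triflate and a MOM ether.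

Step 6
Reactants: 13 2,4-dihydroxy-5-methoxybenzaldehyde
Product: 14 5-methoxy-2,4-bis(methoxymethoxy)benzaldehyde
Conditions: MOMCl, i-Pr2NEt, CH2Cl2, 0 °C → reflux
Reagents that add atoms: chloromethyl methyl ether (MOMCl), COCCl
Why: Williamson-type O-alkylation should protect both phenols, including the hydrogen-bonded C2 hydroxyl, as MOM ethers that tolerate enolate, oxidant, hydride-transfer and fluoride conditions.

Step 7
Reactants: 14 5-methoxy-2,4-bis(methoxymethoxy)benzaldehyde; 15 ethyl acetate
Product: 17 ethyl rac-3-hydroxy-3-[5-methoxy-2,4-bis(methoxymethoxy)phenyl]propanoate, via lithium enolate 16 (not isolated)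
Conditions: LiN(i-Pr)2 (LDA), 15, THF, −78 °C; then 14; AcOH quench
Reagents that add atoms: lithium diisopropylamide, [Li]N(C(C)C)C(C)C (lithium of 16 only)
Why: Aldol addition of the lithium enolate of ethyl acetate to the aldehyde should give the β-hydroxy ester as the racemate, which is acceptable because the carbinol is reset in step 9.

Step 8
Reactants: 17 ethyl rac-3-hydroxy-3-[5-methoxy-2,4-bis(methoxymethoxy)phenyl]propanoate
Product: 18 ethyl 3-[5-methoxy-2,4-bis(methoxymethoxy)phenyl]-3-oxopropanoate
Conditions: Dess–Martin periodinane, CH2Cl2, 0 °C → rt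
Reagents that add atoms: none
Why: Dess–Martin oxidation of the secondary benzylic alcohol should give the β-keto ester under nearly neutral conditions that spare the MOM acetals.

Step 9
Reactants: 18 ethyl 3-[5-methoxy-2,4-bis(methoxymethoxy)phenyl]-3-oxopropanoate
Product: 19 ethyl (S)-3-hydroxy-3-[5-methoxy-2,4-bis(methoxymethoxy)phenyl]propanoate
Conditions: RuCl(p-cymene)[(S,S)-TsDPEN] (1 mol%), HCO2H/Et3N (5:2), DMF, 30 °C
Reagents that add atoms: none
Why: Noyori–Ikariya asymmetric transfer hydrogenation of the aryl ketone, with the aryl ring held against the η6-cymene of the (S,S)-TsDPEN catalyst, should deliver hydride to the face that gives the (S)-carbinol, which becomes C2 of the target.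

Step 10
Reactants: 19 ethyl (S)-3-hydroxy-3-[5-methoxy-2,4-bis(methoxymethoxy)phenyl]propanoate
Product: 20 ethyl (S)-3-[5-methoxy-2,4-bis(methoxymethoxy)phenyl]-3-[(trimethylsilyl)oxy]propanoate
Conditions: TMSCl, imidazole, CH2Cl2, 0 °C; filtration through Et3N-deactivated silica
Reagents that add atoms: chlorotrimethylsilane, C[Si](C)(C)Cl
Why: Silyl ether formation turns the hydroxyl into a fluoride-releasable alkoxide without touching the stereocenter.

Step 11
Reactants: 12 3,5-bis(methoxymethoxy)-4-(3-methylbut-2-en-1-yl)-2-(trimethylsilyl)phenyl trifluoromethanesulfonate; 20 ethyl (S)-3-[5-methoxy-2,4-bis(methoxymethoxy)phenyl]-3-[(trimethylsilyl)oxy]propanoate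
Product: 24 (S)-2-[5-methoxy-2,4-bis(methoxymethoxy)phenyl]-5,7-bis(methoxymethoxy)-6-(3-methylbut-2-en-1-yl)chroman-4-one, via aryne 21 (not isolated), via cesium alkoxide 22 (not isolated), via arylcesium adduct 23 (not isolated)
Conditions: CsF (1.5 equiv), 18-crown-6 (0.3 equiv), 4 Å MS, THF, 0 °C → rt; 12 (1.3 equiv) added slowly
Reagents that add atoms: cesium fluoride, [Cs+].[F-] (cesium of 22 and 23 only)
Why: Proposed new method: fluoride (and then the ethoxide released in each turnover, which is captured as EtOSiMe3) strips silicon from both partners, so that aryne 21 and the proton-free alkoxide 22 are released together; 22 adds through oxygen to the aryne carbon remote from the C5 methoxymethoxy group (future C8a), and the aryl carbanion 23 at C4a attacks the tethered ethyl ester and expels ethoxide, forming the C4–C4a bond. The closest known reaction type is the fluoride-mediated coupling–cyclisation of arynes with methyl salicylates to xanthones (phenoxide addition, then acylation of the aryl anion by the ortho ester), here transferred to an aliphatic β-oxido ester and triggered from a silyl ether. Ring C closes in a 6-exo-trig acyl substitution by the C4a carbanion, the O1–C8a bond being made intermolecularly just before it. No stereocenter is formed: C2 comes from 20 with retention, because only its O–Si bond and not its C–O bond is broken. The step needs regioselective addition to the unsymmetrical aryne, which the C5 alkoxy group secures by inductive polarisation (the known meta-attack on 3-alkoxyarynes, which also puts the carbanion beside that oxygen), and it needs acylation to outrun protonation of 23, which the silyl ether secures by keeping every O–H out of the flask. Slow addition of 12 keeps the concentration of free alkoxide low, which should limit retro-aldol loss and base-mediated ring opening of the flavanone at C2.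

Step 12
Reactants: 24 (S)-2-[5-methoxy-2,4-bis(methoxymethoxy)phenyl]-5,7-bis(methoxymethoxy)-6-(3-methylbut-2-en-1-yl)chroman-4-one
Product: 25 Kushenol V, (2S)-2-(2,4-dihydroxy-5-methoxyphenyl)-5,7-dihydroxy-6-(3-methylbut-2-en-1-yl)chroman-4-one
Conditions: HCl (3 M aq.), MeOH, 50 °C
Reagents that add atoms: none
Why: Acid-catalysed transacetalisation to methanol should remove all four MOM groups at an acidity and temperature low enough to avoid prenyl cyclisation onto the freed C5 or C7 hydroxyl and ring opening at C2.

**Compound list**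

1 | resorcinol (benzene-1,3-diol) | Oc1cccc(O)c1 | starting material
2 | 1,3-bis(methoxymethoxy)benzene | COCOc1cccc(OCOC)c1 | intermediate
3 | prenyl bromide (1-bromo-3-methylbut-2-ene) | CC(C)=CCBr | starting material
4 | [2,6-bis(methoxymethoxy)phenyl]lithium | [Li]c1c(OCOC)cccc1OCOC | intermediate
5 | 1,3-bis(methoxymethoxy)-2-(3-methylbut-2-en-1-yl)benzene | COCOc1cccc(OCOC)c1CC=C(C)C | intermediate
6 | 2-[3,5-bis(methoxymethoxy)-4-(3-methylbut-2-en-1-yl)phenyl]-4,4,5,5-tetramethyl-1,3,2-dioxaborolane | CC1(C)OB(OC1(C)C)c1cc(OCOC)c(CC=C(C)C)c(OCOC)c1 | intermediate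
7 | 3,5-bis(methoxymethoxy)-4-(3-methylbut-2-en-1-yl)phenol | COCOc1cc(O)cc(OCOC)c1CC=C(C)C | intermediate
8 | 2-bromo-3,5-bis(methoxymethoxy)-4-(3-methylbut-2-en-1-yl)phenol | COCOc1cc(O)c(Br)c(OCOC)c1CC=C(C)C | intermediate
9 | [2-bromo-3,5-bis(methoxymethoxy)-4-(3-methylbut-2-en-1-yl)phenoxy]trimethylsilane | COCOc1cc(O[Si](C)(C)C)c(Br)c(OCOC)c1CC=C(C)C | intermediate
10 | [2,4-bis(methoxymethoxy)-3-(3-methylbut-2-en-1-yl)-6-(trimethylsilyloxy)phenyl]lithium | COCOc1cc(O[Si](C)(C)C)c([Li])c(OCOC)c1CC=C(C)C | intermediate
11 | lithium 3,5-bis(methoxymethoxy)-4-(3-methylbut-2-en-1-yl)-2-(trimethylsilyl)phenolate | COCOc1cc([O-])c([Si](C)(C)C)c(OCOC)c1CC=C(C)C.[Li+] | intermediate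
12 | 3,5-bis(methoxymethoxy)-4-(3-methylbut-2-en-1-yl)-2-(trimethylsilyl)phenyl trifluoromethanesulfonate | COCOc1cc(OS(=O)(=O)C(F)(F)F)c([Si](C)(C)C)c(OCOC)c1CC=C(C)C | intermediate
13 | 2,4-dihydroxy-5-methoxybenzaldehyde | COc1cc(C=O)c(O)cc1O | starting material
14 | 5-methoxy-2,4-bis(methoxymethoxy)benzaldehyde | COc1cc(C=O)c(OCOC)cc1OCOC | intermediate
15 | ethyl acetate | CCOC(C)=O | starting material
16 | lithium 1-ethoxyethen-1-olate (lithium enolate of ethyl acetate) | [Li+].[O-]C(=C)OCC | intermediate
17 | ethyl rac-3-hydroxy-3-[5-methoxy-2,4-bis(methoxymethoxy)phenyl]propanoate | COc1cc(C(O)CC(=O)OCC)c(OCOC)cc1OCOC | intermediate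
18 | ethyl 3-[5-methoxy-2,4-bis(methoxymethoxy)phenyl]-3-oxopropanoate | COc1cc(C(=O)CC(=O)OCC)c(OCOC)cc1OCOC | intermediate
19 | ethyl (S)-3-hydroxy-3-[5-methoxy-2,4-bis(methoxymethoxy)phenyl]propanoate | COc1cc([C@@H](O)CC(=O)OCC)c(OCOC)cc1OCOC | intermediate
20 | ethyl (S)-3-[5-methoxy-2,4-bis(methoxymethoxy)phenyl]-3-[(trimethylsilyl)oxy]propanoate | COc1cc([C@@H](O[Si](C)(C)C)CC(=O)OCC)c(OCOC)cc1OCOC | intermediate
21 | 3,5-bis(methoxymethoxy)-4-(3-methylbut-2-en-1-yl)benzyne (1,2-didehydrobenzene) | COCOC1=C(CC=C(C)C)C(OCOC)=CC#C1 | intermediate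
22 | cesium (S)-3-ethoxy-1-[5-methoxy-2,4-bis(methoxymethoxy)phenyl]-3-oxopropan-1-olate | COc1cc([C@@H]([O-])CC(=O)OCC)c(OCOC)cc1OCOC.[Cs+] | intermediate
23 | arylcesium from O-addition of 22 to 21: ethyl (S)-3-[2-cesio-3,5-bis(methoxymethoxy)-4-(3-methylbut-2-en-1-yl)phenoxy]-3-[5-methoxy-2,4-bis(methoxymethoxy)phenyl]propanoate | COc1cc([C@@H](Oc2cc(OCOC)c(CC=C(C)C)c(OCOC)c2[Cs])CC(=O)OCC)c(OCOC)cc1OCOC | intermediate
24 | (S)-2-[5-methoxy-2,4-bis(methoxymethoxy)phenyl]-5,7-bis(methoxymethoxy)-6-(3-methylbut-2-en-1-yl)chroman-4-one | COc1cc([C@@H]2CC(=O)c3c(cc(OCOC)c(CC=C(C)C)c3OCOC)O2)c(OCOC)cc1OCOC | intermediate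
25 | Kushenol V, (2S)-2-(2,4-dihydroxy-5-methoxyphenyl)-5,7-dihydroxy-6-(3-methylbut-2-en-1-yl)chroman-4-one | COc1cc([C@@H]2CC(=O)c3c(cc(O)c(CC=C(C)C)c3O)O2)c(O)cc1O | target

**Step count**

Total step count: 12. Longest linear sequence: 7 steps (steps 1–5, 11, 12; the ring B branch, steps 6–10, 11, 12, is equally long).

**Steps most likely to fail**

1. Step 11 (proposed new method). What may go wrong:
- quenching of the aryl carbanion by adventitious protons or by silicon before it acylates;
- retro-aldol fragmentation or β-elimination of the unmasked alkoxide;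
- capture of the aryne by ethoxide or fluoride;
- base-mediated ring opening of the flavanone, eroding the configuration at C2.

Fallback, known chemistry throughout (asymmetric transfer hydrogenation, Weinreb amidation, Mitsunobu etherification, Parham-type cyclisation). It sets out from keto ester 18 and bromophenol 8 and comes back at 24. Compound 18 is reduced with the enantiomeric catalyst RuCl(p-cymene)[(R,R)-TsDPEN] (HCO2H/Et3N) to ethyl (R)-3-hydroxy-3-[5-methoxy-2,4-bis(methoxymethoxy)phenyl]propanoate F1. F1 is converted with MeNH(OMe)·HCl and i-PrMgCl (THF, −20 °C) into (R)-3-hydroxy-N-methoxy-3-[5-methoxy-2,4-bis(methoxymethoxy)phenyl]-N-methylpropanamide F2. Mitsunobu etherification of F2 with 8 (PPh3, DIAD, toluene, 0 °C) should give, with inversion at the carbinol carbon, (S)-3-[2-bromo-3,5-bis(methoxymethoxy)-4-(3-methylbut-2-en-1-yl)phenoxy]-N-methoxy-3-[5-methoxy-2,4-bis(methoxymethoxy)phenyl]-N-methylpropanamide F3. Bromine–lithium exchange with t-BuLi (THF, −78 °C) should give the corresponding (S)-aryllithium F4, which closes ring C by attack of C4a on the amide carbonyl (same C4–C4a bond) and gives 24 after aqueous work-up, ready for step 12.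

2. Step 3. What may go wrong: the iridium boryl/hydride species may engage the trisubstituted prenyl alkene (hydroboration or double-bond isomerisation) in competition with arene C–H borylation.

Fallback: the oxygen is installed before the prenyl group. It sets out from 2 and comes back at 7. The same borylation of 2 ([Ir(OMe)(cod)]2, dtbpy, B2pin2) should give, at the only C–H without an ortho substituent, 2-[3,5-bis(methoxymethoxy)phenyl]-4,4,5,5-tetramethyl-1,3,2-dioxaborolane F5, which is oxidised in the same flask (H2O2, NaOH) to 3,5-bis(methoxymethoxy)phenol F6. Silylation (TIPSCl, imidazole, DMF) gives [3,5-bis(methoxymethoxy)phenoxy]triisopropylsilane F7. n-BuLi (THF, 0 °C) should lithiate F7 between the two MOM ethers, the bulky silyl ether being no director, to give [2,6-bis(methoxymethoxy)-4-(triisopropylsilyloxy)phenyl]lithium F8. Copper-catalysed allylation of F8 with 3 (CuI) gives [3,5-bis(methoxymethoxy)-4-(3-methylbut-2-en-1-yl)phenoxy]triisopropylsilane F9, and TBAF (THF, 0 °C) then frees phenol 7.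

3. Step 9. What may go wrong: poor facial discrimination and slow hydride transfer to the electron-rich, ortho-alkoxy aryl ketone, which would leave the only stereocenter with insufficient enantiomeric purity.

Fallback: kinetic resolution instead of asymmetric reduction. It sets out from racemic 17 and comes back at 19, leaving out step 8. Lipase from Burkholderia cepacia with vinyl acetate (t-BuOMe, 35 °C) should acylate the (R)-enantiomer, which carries the aryl group as the large substituent, to ethyl (R)-3-acetoxy-3-[5-methoxy-2,4-bis(methoxymethoxy)phenyl]propanoate F10. The unreacted (S)-alcohol 19 is separated by chromatography and carried into step 10.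

**Further compounds**

F1 | step 11 | ethyl (R)-3-hydroxy-3-[5-methoxy-2,4-bis(methoxymethoxy)phenyl]propanoate | COc1cc([C@H](O)CC(=O)OCC)c(OCOC)cc1OCOC
F2 | step 11 | (R)-3-hydroxy-N-methoxy-3-[5-methoxy-2,4-bis(methoxymethoxy)phenyl]-N-methylpropanamide | COc1cc([C@H](O)CC(=O)N(C)OC)c(OCOC)cc1OCOC
F3 | step 11 | (S)-3-[2-bromo-3,5-bis(methoxymethoxy)-4-(3-methylbut-2-en-1-yl)phenoxy]-N-methoxy-3-[5-methoxy-2,4-bis(methoxymethoxy)phenyl]-N-methylpropanamide | COc1cc([C@@H](Oc2cc(OCOC)c(CC=C(C)C)c(OCOC)c2Br)CC(=O)N(C)OC)c(OCOC)cc1OCOC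
F4 | step 11 | (S)-aryllithium from bromine–lithium exchange of F3 | COc1cc([C@@H](Oc2cc(OCOC)c(CC=C(C)C)c(OCOC)c2[Li])CC(=O)N(C)OC)c(OCOC)cc1OCOC
F5 | step 3 | 2-[3,5-bis(methoxymethoxy)phenyl]-4,4,5,5-tetramethyl-1,3,2-dioxaborolane | CC1(C)OB(OC1(C)C)c1cc(OCOC)cc(OCOC)c1
F6 | step 3 | 3,5-bis(methoxymethoxy)phenol | COCOc1cc(O)cc(OCOC)c1
F7 | step 3 | [3,5-bis(methoxymethoxy)phenoxy]triisopropylsilane | COCOc1cc(O[Si](C(C)C)(C(C)C)C(C)C)cc(OCOC)c1
F8 | step 3 | [2,6-bis(methoxymethoxy)-4-(triisopropylsilyloxy)phenyl]lithium | COCOc1cc(O[Si](C(C)C)(C(C)C)C(C)C)cc(OCOC)c1[Li]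
F9 | step 3 | [3,5-bis(methoxymethoxy)-4-(3-methylbut-2-en-1-yl)phenoxy]triisopropylsilane | COCOc1cc(O[Si](C(C)C)(C(C)C)C(C)C)cc(OCOC)c1CC=C(C)C
F10 | step 9 | ethyl (R)-3-acetoxy-3-[5-methoxy-2,4-bis(methoxymethoxy)phenyl]propanoate | COc1cc([C@H](OC(C)=O)CC(=O)OCC)c(OCOC)cc1OCOC
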